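The easy mistake with a rate that sags is to decide why it sags before integrating it, and then to hang the larch answer on that guess. You can leave the cause open.

| flask | L | X | time |
|---|---|---|---|
| birch | 0.400 M | 0.0200 M |  |
| cedar | 1.20 M | 0.0200 M |  |
| ash | 0.400 M | 0.0600 M |  |
| larch | 2.90 M | 0.0200 M | 3.8 h |

| birch run: time / h | birch run: [L] / M | cedar run: time / h | cedar run: [L] / M | ash run: time / h | ash run: [L] / M |
|---|---|---|---|---|---|
| 0.76 | 0.3273 | 0.76 | 1.1049 | 0.76 | 0.2084 |
| 1.5 | 0.2640 | 1.5 | 1.0094 | 1.5 | 0.0934 |
| 2.3 | 0.2046 | 2.3 | 0.9160 | 2.3 | 0.0290 |
| 3.0 | 0.1621 | 3.0 | 0.8409 | 3.0 | 0.0099 |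
| 3.8 | 0.1166 | 3.8 | 0.7631 | 3.8 | 0.0025 |

(standard deviation of a reading: 0.002 M)

1. the exponent of [X] in the starting rate at the charge of the birch run (at the point where two percent of the L have become Q)
2. the exponent of [L] in the starting rate at the charge of the birch run (at the point where two percent of the L have become Q) (one fixed amount of Q, the same in the runs compared)
3. L in the larch run at 3.8 h, as a share of the L charged

- Overall: L -> Q, with X as catalyst.
- Constant volume, constant temperature.
- Bound and free are read together.
- An order is taken over about fifteen percent of the charge, up and down.

Birch, cedar and larch share one charge of X, so write the rate as a falling capacity, the same function of time in these flasks, times L/(K+L), with K the half-saturation constant. This is my assumption. Its integrated rate law needs no knowledge of that function: define the reach as the L lost plus K times the logarithm of the L charged over the L left. At equal time, the reach is the same whatever the charge of L.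

Requiring this of the last readings gives K. Birch lost 0.283 M by 3.8 h and cedar 0.437 M, so K reads 0.197 M and the reach reads 0.526 M.

Now bracket larch. Cedar lost more than birch, so the rate rises with L here, and larch, with its larger charge, should lose at least what cedar lost. It keeps at most 84.9 %. The logarithm is positive, so its loss stays below the reach, and it keeps at least 81.9 %. Putting that lowest L into the logarithm overstates it, so the loss is at least 0.487 M. Putting this loss back understates it, so the loss is at most 0.490 M. My reckoning therefore leaves larch between 83.1 % and 83.2 %.

The forecast gives 83 % (79.5 % to 86 %), inside the outer bracket, with orders 0.97 in X and 0.35 in L, from “Integrating larch from about 0.15 M/h downward”.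

The flask gives 82.9 %, which is 0.20 percentage points below my tightened pair, with orders 0.99 in X and 0.40 in L.

    X + L → Q + X (34.78 M⁻¹ h⁻¹)
    X + L ⇌ XL, settled at all times (4.260 M⁻¹)
    X + L → Qe + L (0.3384 M⁻¹ h⁻¹)

The capacity falls with time, so the reach must be compared at one time and not spread as an hourly mean. Birch's reach at 0.76 h reads 0.112 M. With that order in X taken as one, I assume the ash capacity to be 3.00 times birch's at each time, which gives the ash run a reach of 0.337 M at 0.76 h. Turning half of the ash charge needs a reach of 0.336 M, so this reckoning puts half of the ash charge near 0.76 h, and the ash run reached half at 0.794 h.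

The runs were computed with made-up constants.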